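**Retrosynthetic overview**
1. Feature: in ring B (C1–C8–C7–C6–C5–C9) the carbon C7 sits between C8 and C6, so it is taken out last: target 27 ⇒ enamide triol 26 (oxirane last, directed by C6–OH) ⇒ amine 20 + acid 25 ⇒ 6-acetoxy-7-bromobicyclo[3.3.1]non-7-en-9-one 18 ⇒ dibromocarbene (from bromoform 16) + bicyclo[3.2.1]oct-6-en-8-one 15.
2. 15 ⇒ C8=C6 by selenoxide elimination ⇒ C5–C6 bond by alkylation of the C5 enolate of a ring A α-ketol whose C1 vinyl group has been bromoselenated (12).
3. Ring A ⇒ C9–C1 bond by carbene-catalysed aldehyde–ketone benzoin of keto aldehyde 10; C3 comes from N-Boc-L-aspartic acid 4-methyl ester 1, C4 from a Brown allylation, the vinyl ketone from the side-chain carboxyl.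
4. Acid 25 ⇒ hex-5-enoyl chloride + pentylmagnesium bromide, then cross metathesis with acrylic acid.
5. Ring order: ring A (step 8) → two-carbon alkene bridge, giving the bicyclo[3.2.1] core (steps 10–11) → ring B by one-carbon enlargement (step 12) → oxirane (step 18).

Key step: step 12

Remark: core atoms keep the target numbering throughout (C1 hydroxylated bridgehead, C2 CH2, C3 N-bearing, C4 carbinol, C5 bridgehead CH, C6 carbinol, C7/C8 oxirane carbons, C9 ketone; ring A = C1–C2–C3–C4–C5–C9); "exo" means the face turned toward C9.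

Step 1
Reactants: 1 N-Boc-L-aspartic acid 4-methyl ester
Product: 2 methyl (3S)-3-[(tert-butoxycarbonyl)amino]-4-hydroxybutanoate
Conditions: BH3·SMe2, THF, 0 °C to rt; MeOH quench
Reagents that add atoms: none
Why: Borane reduces the free carboxylic acid through its acyloxyborane far faster than the methyl ester or the carbamate (chemoselective acid reduction), so C3 is carried over unchanged.

Step 2
Reactants: 2 methyl (3S)-3-[(tert-butoxycarbonyl)amino]-4-hydroxybutanoate
Product: 3 methyl (3S)-3-[(tert-butoxycarbonyl)amino]-4-oxobutanoate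
Conditions: Dess–Martin periodinane, NaHCO3, CH2Cl2, 0 °C to rt; used crude
Reagents that add atoms: none
Why: Dess–Martin oxidation under buffered, non-basic conditions should give the configurationally labile α-amino aldehyde without epimerisation at C3, provided it is used at once.

Step 3
Reactants: 3 methyl (3S)-3-[(tert-butoxycarbonyl)amino]-4-oxobutanoate
Product: 5 tert-butyl N-[(2R,3S)-2-allyl-5-oxotetrahydrofuran-3-yl]carbamate, via hydroxy ester 4 (not isolated)
Conditions: (+)-Ipc2B(allyl), Et2O, −78 °C; NaBO3·4H2O, THF/H2O; PPTS (cat.), PhH, 50 °C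
Reagents that add atoms: (+)-B-allyldiisopinocampheylborane (the reagent from (−)-α-pinene) C=CCB([C@H]1C[C@H]2C[C@@H]([C@@H]1C)C2(C)C)[C@H]1C[C@H]2C[C@@H]([C@@H]1C)C2(C)C
Why: Brown allylboration through a chair Zimmerman–Traxler transition state adds allyl to the Re face of the aldehyde under reagent control (also the Felkin face of the (S)-α-carbamato aldehyde), which sets C4 as (R) with its oxygen later cis to C3–N on ring A, and the γ-hydroxy ester then lactonises under mild acid.

Step 4
Reactants: 5 tert-butyl N-[(2R,3S)-2-allyl-5-oxotetrahydrofuran-3-yl]carbamate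
Product: 6 (3S,4R)-3-[(tert-butoxycarbonyl)amino]-4-hydroxy-N-methoxy-N-methylhept-6-enamide
Conditions: MeNHOMe·HCl, i-PrMgCl, THF, −20 to 0 °C
Reagents that add atoms: N,O-dimethylhydroxylamine hydrochloride CNOC.Cl
Why: Weinreb amide formation: the chloromagnesium amide of N,O-dimethylhydroxylamine opens the γ-lactone at the acyl carbon, and the carbamate N–H only consumes an extra equivalent of base.

Step 5
Reactants: 6 (3S,4R)-3-[(tert-butoxycarbonyl)amino]-4-hydroxy-N-methoxy-N-methylhept-6-enamide
Product: 7 tert-butyl (4S,5R)-5-allyl-4-[2-(methoxy(methyl)amino)-2-oxoethyl]-2,2-dimethyloxazolidine-3-carboxylate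
Conditions: 2,2-dimethoxypropane, BF3·OEt2 (cat.), acetone, rt
Reagents that add atoms: 2,2-dimethoxypropane COC(C)(C)OC
Why: Acid-catalysed N,O-acetonide formation ties C3–N and C4–O into a cis-fused oxazolidine, which protects both groups at once and removes the N–H that would otherwise add to the enone of step 6 (aza-Michael closure to a piperidinone) or react under the basic carbene conditions later.

Step 6
Reactants: 7 tert-butyl (4S,5R)-5-allyl-4-[2-(methoxy(methyl)amino)-2-oxoethyl]-2,2-dimethyloxazolidine-3-carboxylate; 8 vinylmagnesium bromide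
Product: 9 tert-butyl (4S,5R)-5-allyl-2,2-dimethyl-4-(2-oxobut-3-en-1-yl)oxazolidine-3-carboxylate
Conditions: THF, −78 to 0 °C; inverse quench into cold 1 M HCl
Reagents that add atoms: none
Why: Weinreb ketone synthesis: the chelated tetrahedral adduct prevents over-addition, and quenching into acid protonates the liberated N,O-dimethylhydroxylamine before it can add to the vinyl ketone.

Step 7
Reactants: 9 tert-butyl (4S,5R)-5-allyl-2,2-dimethyl-4-(2-oxobut-3-en-1-yl)oxazolidine-3-carboxylate
Product: 10 tert-butyl (4S,5R)-2,2-dimethyl-4-(2-oxobut-3-en-1-yl)-5-(2-oxoethyl)oxazolidine-3-carboxylate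
Conditions: O3, CH2Cl2, −78 °C, Sudan red end point; PPh3
Reagents that add atoms: ozone [O-][O+]=O
Why: Ozone reacts with the isolated monosubstituted alkene much faster than with the electron-poor enone, so ozonolysis stopped at the indicator end point and reduced with PPh3 should unmask the C9 aldehyde selectively.

Step 8
Reactants: 10 tert-butyl (4S,5R)-2,2-dimethyl-4-(2-oxobut-3-en-1-yl)-5-(2-oxoethyl)oxazolidine-3-carboxylate
Product: 11 tert-butyl (3aS,5S,7aR)-5-hydroxy-2,2-dimethyl-6-oxo-5-vinylhexahydrobenzo[d]oxazole-3(2H)-carboxylate (ring A; C1–OH cis to C3–N and C4–O; vinyl trans)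
Conditions: cis-5a,10b-dihydro-2-(pentafluorophenyl)-4H,6H-indeno[2,1-b][1,2,4]triazolo[4,3-d][1,4]oxazinium tetrafluoroborate (15 mol%, one enantiomer), Et3N (15 mol%), PhMe, rt, 0.02 M
Reagents that add atoms: none
Why: Intramolecular crossed aldehyde–ketone benzoin reaction: the Breslow intermediate at C9 adds 1,2 to the C1 ketone through a six-membered transition state (conjugate addition would need an eight-membered one) and closes ring A by 6-exo-trig attack, the catalyst antipode being chosen so that the ketone face attacked places the C1 hydroxyl cis to C3–N and C4–O and the vinyl group trans to them.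

Step 9
Reactants: 11 tert-butyl (3aS,5S,7aR)-5-hydroxy-2,2-dimethyl-6-oxo-5-vinylhexahydrobenzo[d]oxazole-3(2H)-carboxylate
Product: 12 tert-butyl (3aS,5S,7aR)-2,2-dimethyl-6-oxo-5-(triethylsilyloxy)-5-vinylhexahydrobenzo[d]oxazole-3(2H)-carboxylate
Conditions: Et3SiOTf, 2,6-lutidine, CH2Cl2, −78 °C
Reagents that add atoms: triethylsilyl trifluoromethanesulfonate CC[Si](CC)(CC)OS(=O)(=O)C(F)(F)F
Why: Silylation of the tertiary α-ketol hydroxyl with the silyl triflate at low temperature (faster than enol silylation of the ketone) blocks retro-benzoin and α-ketol rearrangement in the basic step that follows.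

Step 10
Reactants: 12 tert-butyl (3aS,5S,7aR)-2,2-dimethyl-6-oxo-5-(triethylsilyloxy)-5-vinylhexahydrobenzo[d]oxazole-3(2H)-carboxylate
Product: 14 bicyclo[3.2.1]octan-8-one carrying C1–OSiEt3 and C8–SePh (both C8 epimers) with the N-Boc acetonide across exo C3–N and exo C4–O, via bromoselenide 13 (not isolated)
Conditions: PhSeBr, CH2Cl2, −78 °C; then LiN(SiMe3)2, THF, −78 to 0 °C
Reagents that add atoms: phenylselenyl bromide Br[Se]c1ccccc1
Why: Electrophilic bromoselenation puts selenium on C8 and bromide on the terminal C6 (bromide opens the seleniranium ion at the unhindered carbon remote from the electron-withdrawing C1 oxygen), and the only possible enolate of the C9 ketone, at C5, then displaces bromide in a 5-exo-tet intramolecular alkylation on the face of the axial C1 side chain, which forms C5–C6 irreversibly and fixes C5.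

Step 11
Reactants: 14 bicyclo[3.2.1]octan-8-one carrying C1–OSiEt3 and C8–SePh
Product: 15 bicyclo[3.2.1]oct-6-en-8-one carrying C1–OSiEt3 and the C8=C6 alkene with the N-Boc acetonide across exo C3–N and exo C4–O
Conditions: mCPBA, CH2Cl2, −78 °C; then i-Pr2NH, warm to 40 °C
Reagents that add atoms: none
Why: Selenoxide syn-elimination can take hydrogen only from C6 because C1 is quaternary, and so delivers the strained C8=C6 bond under mild conditions, a closure that olefin metathesis of a 1,3-divinyl ring could not achieve against the strain of a norbornene-type alkene.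

Step 12
Reactants: 15 bicyclo[3.2.1]oct-6-en-8-one carrying C1–OSiEt3 and the N-Boc acetonide; 16 bromoform
Product: 18 6-exo-acetoxy-7-bromobicyclo[3.3.1]non-7-en-9-one carrying C1–OSiEt3 and the N-Boc acetonide, via dibromocyclopropane 17 (not isolated)
Conditions: CHBr3, 50% aq NaOH, BnEt3NCl (cat.), CH2Cl2, 0 °C to rt; then AgOAc, NaOAc, AcOH, 60 °C
Reagents that add atoms: silver acetate CC(=O)[O-].[Ag+]
Why: Dibromocarbene, generated from bromoform by α-elimination under phase transfer, adds in a concerted [2+1] fashion to the strained C8=C6 bond on the exo face, because the endo face is covered by the C2–C3–C4 bridge whose C3–H points into it; this makes the C7–C8 and C7–C6 bonds. AgOAc (monovalent silver) then pulls off the bromide that lies cis to the C1–C8 and C5–C6 ring bonds, and its loss is concerted with disrotatory two-electron electrocyclic opening of the cyclopropane, which breaks the old C8–C6 bond, so ring B (C1–C8–C7–C6–C5–C9) is closed not by a cyclisation mode but by one-carbon enlargement of the five-membered ring. The resulting 2-bromoallyl cation C8–C7–C6 is trapped by acetate at C6 from the exo face, which is the face the bromide left from and the one free of ring A, so the new C6 stereocentre has its oxygen syn to C9 as the target requires. The closest known reaction type is dihalocarbene addition to norbornene-type alkenes with silver-assisted cyclopropyl-to-allyl ring expansion to 2-bromoallyl acetates. The step needs exo addition, capture at C6 and not at C8, and no 1,2-shift from C1 into the cation: C8 is neopentylic beside the quaternary C1, whose triethylsilyloxy group also withdraws charge from that terminus, and the delocalised cation is paired with acetate at silver and should collapse before it rearranges. The ketone has no enolisable hydrogen (C1 quaternary, C5 bridgehead) and nitrogen has no N–H, so the basic carbene conditions find nothing to deprotonate.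

Step 13
Reactants: 18 6-exo-acetoxy-7-bromobicyclo[3.3.1]non-7-en-9-one carrying C1–OSiEt3 and the N-Boc acetonide
Product: 19 6-exo-acetoxybicyclo[3.3.1]non-7-en-9-one carrying C1–OSiEt3 and the N-Boc acetonide
Conditions: Bu3SnH, AIBN, PhMe, 90 °C
Reagents that add atoms: none
Why: Radical chain hydrodebromination: the tributylstannyl radical abstracts the vinylic bromine and the σ-vinyl radical at C7 is quenched by Bu3SnH, the allylic acetate being unable to leave by β-scission because that would give a six-membered cyclic allene.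

Step 14
Reactants: 19 6-exo-acetoxybicyclo[3.3.1]non-7-en-9-one carrying C1–OSiEt3 and the N-Boc acetonide
Product: 20 3-exo-amino-1,4-exo,6-exo-trihydroxybicyclo[3.3.1]non-7-en-9-one hydrochloride
Conditions: 3 M HCl in MeOH, 0 to 35 °C; then H2O, concentrate
Reagents that add atoms: hydrogen chloride Cl
Why: Acidic methanolysis removes the N,O-acetonide, the Boc group and the triethylsilyl ether and transesterifies the C6 acetate, so the C6 alkoxide is never formed and base-induced retro-aldol cleavage of C5–C6 (which would release an enal) is avoided; the amine is kept as its hydrochloride.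

Step 15
Reactants: 21 hex-5-enoyl chloride; 22 pentylmagnesium bromide
Product: 23 undec-1-en-6-one
Conditions: Fe(acac)3 (3 mol%), THF, −78 °C
Reagents that add atoms: none
Why: Iron-catalysed acylation of the Grignard reagent by the acid chloride is much faster than Grignard addition to the ketone formed, and the terminal alkene is inert.

Step 16
Reactants: 23 undec-1-en-6-one; 24 acrylic acid
Product: 25 (E)-7-oxododec-2-enoic acid
Conditions: second-generation Grubbs catalyst RuCl2(=CHPh)(PCy3)(H2IMes) (5 mol%), CH2Cl2, 40 °C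
Reagents that add atoms: none
Why: Olefin cross metathesis between the terminal alkene and excess acrylic acid is selective for the hetero-coupled product and gives the E-configured conjugated acid under thermodynamic control.

Step 17
Reactants: 20 3-exo-amino-1,4-exo,6-exo-trihydroxybicyclo[3.3.1]non-7-en-9-one hydrochloride; 25 (E)-7-oxododec-2-enoic acid
Product: 26 (E)-N-[1,4-exo,6-exo-trihydroxy-9-oxobicyclo[3.3.1]non-7-en-3-exo-yl]-7-oxododec-2-enamide
Conditions: EDC·HCl, 1-hydroxybenzotriazole, i-Pr2NEt, DMF, 0 °C to rt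
Reagents that add atoms: none
Why: Carbodiimide–hydroxybenzotriazole amide coupling: the primary amine liberated in situ is far more nucleophilic than the three hydroxyl groups, so acylation should occur on nitrogen only, and the tertiary amine base is too weak to form the C6 alkoxide.

Step 18
Reactants: 26 (E)-N-[1,4-exo,6-exo-trihydroxy-9-oxobicyclo[3.3.1]non-7-en-3-exo-yl]-7-oxododec-2-enamide
Product: 27 target
Conditions: VO(acac)2 (10 mol%), t-BuOOH, CH2Cl2, 0 °C to rt
Reagents that add atoms: tert-butyl hydroperoxide CC(C)(C)OO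
Why: Vanadium-catalysed hydroxyl-directed epoxidation: the pseudoaxial exo C6 hydroxyl binds the vanadium peroxide and delivers oxygen to the exo face of C7=C8 (also the face free of ring A), setting C7 and C8 cis to C6–OH as in the target, while the electron-poor side-chain alkene is not epoxidised.

**Compound list**
1 | N-Boc-L-aspartic acid 4-methyl ester | CC(C)(C)OC(=O)N[C@@H](CC(=O)OC)C(=O)O | starting material
2 | methyl (3S)-3-[(tert-butoxycarbonyl)amino]-4-hydroxybutanoate | CC(C)(C)OC(=O)N[C@@H](CC(=O)OC)CO | intermediate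
3 | methyl (3S)-3-[(tert-butoxycarbonyl)amino]-4-oxobutanoate | CC(C)(C)OC(=O)N[C@@H](CC(=O)OC)C=O | intermediate
4 | methyl (3S,4R)-3-[(tert-butoxycarbonyl)amino]-4-hydroxyhept-6-enoate | COC(=O)C[C@H](NC(=O)OC(C)(C)C)[C@H](O)CC=C | intermediate
5 | tert-butyl N-[(2R,3S)-2-allyl-5-oxotetrahydrofuran-3-yl]carbamate (trans lactone) | O=C1C[C@H](NC(=O)OC(C)(C)C)[C@@H](CC=C)O1 | intermediate
6 | (3S,4R)-3-[(tert-butoxycarbonyl)amino]-4-hydroxy-N-methoxy-N-methylhept-6-enamide | CON(C)C(=O)C[C@H](NC(=O)OC(C)(C)C)[C@H](O)CC=C | intermediate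
7 | tert-butyl (4S,5R)-5-allyl-4-[2-(methoxy(methyl)amino)-2-oxoethyl]-2,2-dimethyloxazolidine-3-carboxylate | CON(C)C(=O)C[C@H]1[C@@H](CC=C)OC(C)(C)N1C(=O)OC(C)(C)C | intermediate
8 | vinylmagnesium bromide | C=C[Mg]Br | starting material
9 | tert-butyl (4S,5R)-5-allyl-2,2-dimethyl-4-(2-oxobut-3-en-1-yl)oxazolidine-3-carboxylate | C=CC(=O)C[C@H]1[C@@H](CC=C)OC(C)(C)N1C(=O)OC(C)(C)C | intermediate
10 | tert-butyl (4S,5R)-2,2-dimethyl-4-(2-oxobut-3-en-1-yl)-5-(2-oxoethyl)oxazolidine-3-carboxylate | C=CC(=O)C[C@H]1[C@@H](CC=O)OC(C)(C)N1C(=O)OC(C)(C)C | intermediate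
11 | tert-butyl (3aS,5S,7aR)-5-hydroxy-2,2-dimethyl-6-oxo-5-vinylhexahydrobenzo[d]oxazole-3(2H)-carboxylate (ring A α-ketol; C1–OH cis to C3–N and C4–O) | C=C[C@@]1(O)C[C@H]2[C@@H](CC1=O)OC(C)(C)N2C(=O)OC(C)(C)C | intermediate
12 | tert-butyl (3aS,5S,7aR)-2,2-dimethyl-6-oxo-5-(triethylsilyloxy)-5-vinylhexahydrobenzo[d]oxazole-3(2H)-carboxylate | C=C[C@@]1(O[Si](CC)(CC)CC)C[C@H]2[C@@H](CC1=O)OC(C)(C)N2C(=O)OC(C)(C)C | intermediate
13 | bromoselenide: 12 with the vinyl group replaced by 2-bromo-1-(phenylselanyl)ethyl (both C8 epimers) | BrCC([Se]c1ccccc1)[C@@]1(O[Si](CC)(CC)CC)C[C@H]2[C@@H](CC1=O)OC(C)(C)N2C(=O)OC(C)(C)C | intermediate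
14 | bicyclo[3.2.1]octan-8-one: C1–OSiEt3, C8–SePh (both epimers), N-Boc-2,2-dimethyloxazolidine across exo C3–N and exo C4–O | CC[Si](CC)(CC)O[C@@]12C[C@H]3[C@@H]([C@@H](CC1[Se]c1ccccc1)C2=O)OC(C)(C)N3C(=O)OC(C)(C)C | intermediate
15 | bicyclo[3.2.1]oct-6-en-8-one: C1–OSiEt3, C8=C6, N-Boc-2,2-dimethyloxazolidine across exo C3–N and exo C4–O | CC[Si](CC)(CC)O[C@@]12C[C@H]3[C@@H]([C@@H](C=C1)C2=O)OC(C)(C)N3C(=O)OC(C)(C)C | intermediate
16 | bromoform | BrC(Br)Br | starting material
17 | exo gem-dibromocyclopropane of 15 (C7Br2 fused to C8–C6 on the C9 face) | CC[Si](CC)(CC)O[C@@]12C[C@H]3[C@@H]([C@@H]([C@H]4[C@@H]1C4(Br)Br)C2=O)OC(C)(C)N3C(=O)OC(C)(C)C | intermediate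
18 | 6-exo-acetoxy-7-bromobicyclo[3.3.1]non-7-en-9-one: C1–OSiEt3, N-Boc acetonide across C3–N/C4–O | CC[Si](CC)(CC)O[C@@]12C[C@H]3[C@@H]([C@@H]([C@H](OC(C)=O)C(Br)=C1)C2=O)OC(C)(C)N3C(=O)OC(C)(C)C | intermediate
19 | 6-exo-acetoxybicyclo[3.3.1]non-7-en-9-one: C1–OSiEt3, N-Boc acetonide across C3–N/C4–O | CC[Si](CC)(CC)O[C@@]12C[C@H]3[C@@H]([C@@H]([C@H](OC(C)=O)C=C1)C2=O)OC(C)(C)N3C(=O)OC(C)(C)C | intermediate
20 | 3-exo-amino-1,4-exo,6-exo-trihydroxybicyclo[3.3.1]non-7-en-9-one hydrochloride | N[C@H]1C[C@@]2(O)C(=O)[C@H]([C@H](O)C=C2)[C@H]1O.Cl | intermediate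
21 | hex-5-enoyl chloride | C=CCCCC(=O)Cl | starting material
22 | pentylmagnesium bromide | CCCCC[Mg]Br | starting material
23 | undec-1-en-6-one | CCCCCC(=O)CCCC=C | intermediate
24 | acrylic acid | C=CC(=O)O | starting material
25 | (E)-7-oxododec-2-enoic acid | CCCCCC(=O)CCC/C=C/C(=O)O | intermediate
26 | (E)-N-[1,4-exo,6-exo-trihydroxy-9-oxobicyclo[3.3.1]non-7-en-3-exo-yl]-7-oxododec-2-enamide | CCCCCC(=O)CCC/C=C/C(=O)N[C@H]1C[C@@]2(O)C(=O)[C@H]([C@H](O)C=C2)[C@H]1O | intermediate
27 | target | CCCCCC(=O)CCC/C=C/C(=O)N[C@H]1C[C@@]2(O)C(=O)[C@H]([C@H](O)[C@@H]3O[C@@H]32)[C@H]1O | target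

**Step count**
Total: 18 steps. Longest linear sequence: 16 steps (1–14, 17, 18).

**Steps most likely to fail**

Step 12. The alkene is deactivated by the homoconjugated C9 carbonyl and the allylic C1 oxygen, so carbene addition may be slow while tribromomethyl anion or hydroxide add to the strained ketone. The ketone also retards ionisation of the cyclopropyl bromide. The acetonide or the silyl ether may be partly lost in warm acetic acid, which is without consequence because step 14 removes them. Fallback: the ring expansion is run with C9 at the alcohol level. From 15, NaBH4 in MeOH at 0 °C (hydride from the alkene side of C9) should give C9 alcohol F1, which Et3SiOTf/2,6-lutidine converts to bis-silyl ether F2. CHBr3/50% NaOH/BnEt3NCl then gives exo dibromocyclopropane F3, opened by AgOAc/AcOH to bromoallyl acetate F4. Bu3SnH/AIBN gives debrominated acetate F5, HF·pyridine in THF removes both silyl groups to give diol F6, and Dess–Martin periodinane oxidises only the secondary C9 hydroxyl to ketol acetate F7. 3 M HCl in MeOH then returns to the route at 20.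

Step 8. Conjugate addition of the Breslow intermediate (intermolecular Stetter-type oligomerisation) or of the free carbene to the vinyl ketone may drain material irreversibly while the 1,2-adduct forms reversibly, and facial control at C1 may be incomplete. Fallback: the enone is masked before ring closure. From 10, PhSeH (CH2Cl2, 0 °C) adds to the enone to give selanyl keto aldehyde F8. The same carbene-catalysed benzoin gives selanyl ketol F9, now without an irreversible exit, so an unwanted C1 epimer can be returned to the equilibrium by retro-benzoin under the same catalyst. H2O2/pyridine (selenoxide elimination) restores the vinyl group and returns to the route at 11.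

Step 14. During the slow acid methanolysis of the hindered acetate, the free β-hydroxy ketone may open by retro-aldol cleavage of C5–C6, or C2 may shift from C1 to C9 (α-ketol rearrangement, driven by conjugation of the new C1 ketone with C8=C7). Ketalisation of C9 and incomplete acetate cleavage are further possibilities. Fallback: the order is changed so that the oxirane is in place before the α-ketol is unmasked. From 19, Me3SnOH (1,2-dichloroethane, 60 °C) cleaves the acetate under neutral conditions to allylic alcohol F10, and VO(acac)2/t-BuOOH gives epoxy alcohol F11. Aqueous CF3CO2H at 0 °C removes acetonide, Boc and silyl ether to give amino epoxy triol trifluoroacetate F12, and coupling with 25 under the conditions of step 17 reaches 27 directly.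

**Further compounds**
F1 | step 12 | C9 alcohol of 15 (OH on the ring A side) | CC[Si](CC)(CC)O[C@@]12C[C@H]3[C@@H]([C@@H](C=C1)[C@@H]2O)OC(C)(C)N3C(=O)OC(C)(C)C
F2 | step 12 | C1,C9-bis(triethylsilyl) ether | CC[Si](CC)(CC)O[C@@]12C[C@H]3[C@@H]([C@@H](C=C1)[C@@H]2O[Si](CC)(CC)CC)OC(C)(C)N3C(=O)OC(C)(C)C
F3 | step 12 | exo gem-dibromocyclopropane of F2 | CC[Si](CC)(CC)O[C@@]12C[C@H]3[C@@H]([C@@H]([C@H]4[C@@H]1C4(Br)Br)[C@@H]2O[Si](CC)(CC)CC)OC(C)(C)N3C(=O)OC(C)(C)C
F4 | step 12 | 6-exo-acetoxy-7-bromobicyclo[3.3.1]non-7-ene with C1 and C9 triethylsilyl ethers | CC[Si](CC)(CC)O[C@@]12C[C@H]3[C@@H]([C@@H]([C@H](OC(C)=O)C(Br)=C1)[C@@H]2O[Si](CC)(CC)CC)OC(C)(C)N3C(=O)OC(C)(C)C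
F5 | step 12 | debrominated acetate with C1 and C9 triethylsilyl ethers | CC[Si](CC)(CC)O[C@@]12C[C@H]3[C@@H]([C@@H]([C@H](OC(C)=O)C=C1)[C@@H]2O[Si](CC)(CC)CC)OC(C)(C)N3C(=O)OC(C)(C)C
F6 | step 12 | C1,C9-diol 6-acetate | O[C@@]12C[C@H]3[C@@H]([C@@H]([C@H](OC(C)=O)C=C1)[C@@H]2O)OC(C)(C)N3C(=O)OC(C)(C)C
F7 | step 12 | C1-hydroxy C9-ketone 6-acetate (ketol acetate) | O[C@@]12C[C@H]3[C@@H]([C@@H]([C@H](OC(C)=O)C=C1)C2=O)OC(C)(C)N3C(=O)OC(C)(C)C
F8 | step 8 | tert-butyl (4S,5R)-2,2-dimethyl-4-[2-oxo-4-(phenylselanyl)butyl]-5-(2-oxoethyl)oxazolidine-3-carboxylate | c1ccccc1[Se]CCC(=O)C[C@H]1[C@@H](CC=O)OC(C)(C)N1C(=O)OC(C)(C)C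
F9 | step 8 | ring A α-ketol carrying 2-(phenylselanyl)ethyl at C1 | c1ccccc1[Se]CC[C@@]1(O)C[C@H]2[C@@H](CC1=O)OC(C)(C)N2C(=O)OC(C)(C)C
F10 | step 14 | 6-exo-hydroxybicyclo[3.3.1]non-7-en-9-one with C1–OSiEt3 and N-Boc acetonide | CC[Si](CC)(CC)O[C@@]12C[C@H]3[C@@H]([C@@H]([C@H](O)C=C1)C2=O)OC(C)(C)N3C(=O)OC(C)(C)C
F11 | step 14 | 7,8-exo-epoxide of F10 | CC[Si](CC)(CC)O[C@@]12C[C@H]3[C@@H]([C@@H]([C@H](O)[C@@H]4O[C@@H]41)C2=O)OC(C)(C)N3C(=O)OC(C)(C)C
F12 | step 14 | amino epoxy triol trifluoroacetate | N[C@H]1C[C@@]2(O)C(=O)[C@H]([C@H](O)[C@@H]3O[C@@H]32)[C@H]1O.OC(=O)C(F)(F)F
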